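**Plan**

1. Retrosynthetic cuts, in order: the C7 prenyl group back to a C7 ketone (its CH2–CH= bond, then the C7=CH2 carbon); the C1–C8 bond; the C5–C6 bond, giving a symmetric 3,5-diprenyl aroylphloroglucinol and a bromomethyl ketone; the two aryl–prenyl bonds and the aryl–CO bond.
2. Enabling feature: in the bicyclo[3.3.1]nonane, C1 and C5 are bridgeheads, C9 is the bridging ketone and C6–C7–C8 the saturated bridge. A ketone held temporarily at C7 makes quaternary C8 an enolate carbon, and C1 is the prenyl-bearing enolate carbon of the dearomatised triketone ring, so C1–C8 joins two nucleophilic carbons and is made by oxidation.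
3. Forward order: protected aroylphloroglucinol, double C-prenylation, dearomative C5 alkylation (the arene becomes ring B: C1–C5 plus C9), oxidative closure of ring A (C1, C9, C5, C6, C7, C8), conversion of C7=O into the endo prenyl group, one fluoride deprotection.
4. Stereochemistry: C5 from a chiral ammonium ion pair in the alkylation; C1 dictated by C5 through the three-atom tether; C8 from the chair-like closure of the key step; C7 from exo-face hydroboration of a C7 methylene group.

Key step: step 9

Remark: atoms carry the usual numbering of this compound class (C1/C5 bridgeheads, C2–C3–C4 the enolised β-diketone bridge, C6–C7–C8 the saturated bridge, C9 the bridging ketone); descriptors refer to the tautomers drawn.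
Remark: the side-chain stereocentre of 10–14 becomes C8 and is planarised in step 9, so its configuration is immaterial; the (R) series is drawn and the racemate would serve equally.
Remark: enol O-alkylation in step 11 is drawn at O4; the O2 regioisomer, if formed, converges on 23 in step 13.

**Route**

Step 1
Reactants: 1 phloroglucinol
Product: 2 1,3,5-tris(methoxymethoxy)benzene
Conditions: NaH, MeOCH2Cl, DMF, 0 °C → rt
Reagents that add atoms: chloromethyl methyl ether, COCCl
Why: Williamson O-alkylation of the triphenoxide by the hard chloromethyl ether should give the tris-acetal, whose oxygen pairs later direct ring lithiation.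

Step 2
Reactants: 3 methyl 3,4-dihydroxybenzoate
Product: 4 methyl 3,4-bis(triisopropylsilyloxy)benzoate
Conditions: i-Pr3SiCl, imidazole, DMAP (cat.), DMF, rt → 40 °C
Reagents that add atoms: chlorotriisopropylsilane, CC(C)[Si](Cl)(C(C)C)C(C)C
Why: Imidazole-promoted O-silylation of both catechol hydroxyls; triisopropylsilyl ethers are chosen because they should survive the amine, hydroxide and amide bases, the ylide and the borane used later and leave with fluoride at the end.

Step 3
Reactants: 2 1,3,5-tris(methoxymethoxy)benzene; 4 methyl 3,4-bis(triisopropylsilyloxy)benzoate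
Product: 6 [3,4-bis(triisopropylsilyloxy)phenyl][2,4,6-tris(methoxymethoxy)phenyl]methanone, via aryllithium 5 (not isolated)
Conditions: n-BuLi, TMEDA, THF, 0 °C; then 4, −78 °C → rt
Reagents that add atoms: n-butyllithium, [Li]CCCC (lithium in 5 only)
Why: Directed ortho-lithiation between two acetal oxygens followed by nucleophilic acyl substitution on the ester; the ketone, flanked by two ortho substituents, is too hindered for a second addition.

Step 4
Reactants: 6 [3,4-bis(triisopropylsilyloxy)phenyl][2,4,6-tris(methoxymethoxy)phenyl]methanone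
Product: 7 [3,4-bis(triisopropylsilyloxy)phenyl](2,4,6-trihydroxyphenyl)methanone
Conditions: HCl (cat.), MeOH/THF, 45 °C
Reagents that add atoms: none
Why: Acid-catalysed acetal exchange with methanol removes the three methoxymethyl groups as dimethoxymethane, while aryl triisopropylsilyl ethers are inert to dilute methanolic acid.

Step 5
Reactants: 7 [3,4-bis(triisopropylsilyloxy)phenyl](2,4,6-trihydroxyphenyl)methanone; 8 prenyl bromide (1-bromo-3-methylbut-2-ene), first equivalent
Product: 9 [3,4-bis(triisopropylsilyloxy)phenyl][2,4,6-trihydroxy-3,5-bis(3-methylbut-2-en-1-yl)phenyl]methanone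
Conditions: 8 (2.2 equiv in all), DBU (2.2 equiv), THF, 0 °C → rt
Reagents that add atoms: prenyl bromide (second equivalent of 8), CC(C)=CCBr
Why: Two successive SN2 C-alkylations of the ambident phloroglucinolate, one at each free ring carbon and each consuming one equivalent of the bromide (aromatic C-prenylation), are the standard entry to 3,5-diprenyl acylphloroglucinols; the amidine base in THF avoids hydroxide, which could attack the aryl silyl ethers.

Step 6
Reactants: 10 (R)-3,7-dimethylocta-1,6-diene (β-citronellene)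
Product: 11 (R)-3,7-dimethyloct-6-en-2-one
Conditions: PdCl2 (10 mol %), CuCl (co-catalyst), O2 (1 atm), DMF/H2O, rt
Reagents that add atoms: water, O
Why: Wacker–Tsuji oxidation; divalent palladium should hydroxypalladate only the monosubstituted alkene in the Markovnikov sense to give the methyl ketone, the trisubstituted alkene being inert.

Step 7
Reactants: 11 (R)-3,7-dimethyloct-6-en-2-one
Product: 13 (R)-1-bromo-3,7-dimethyloct-6-en-2-one, via silyl enol ether 12 (not isolated)
Conditions: LiN(i-Pr)2, THF, −78 °C; Me3SiCl; then NBS, THF, −78 → 0 °C (enol ether used crude)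
Reagents that add atoms: chlorotrimethylsilane, C[Si](C)(C)Cl (silyl group in 12 only); N-bromosuccinimide, O=C1CCC(=O)N1Br
Why: Kinetic deprotonation at the methyl group rather than the methine, O-silylation, then electrophilic bromination of the terminal silyl enol ether, which should react with NBS far faster than the trisubstituted alkene.

Step 8
Reactants: 9 [3,4-bis(triisopropylsilyloxy)phenyl][2,4,6-trihydroxy-3,5-bis(3-methylbut-2-en-1-yl)phenyl]methanone; 13 (R)-1-bromo-3,7-dimethyloct-6-en-2-one
Product: 14 (6S)-4-[3,4-bis(triisopropylsilyloxy)benzoyl]-6-[(3R)-3,7-dimethyl-2-oxooct-6-en-1-yl]-3,5-dihydroxy-2,6-bis(3-methylbut-2-en-1-yl)cyclohexa-2,4-dien-1-one (ring C6 is the later C5)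
Conditions: O-allyl-N-(9-anthracenylmethyl)cinchonidinium or -cinchoninium bromide (10 mol %), CsOH·H2O, toluene/CH2Cl2, −40 °C
Reagents that add atoms: none
Why: Proposed new method: the caesium phenoxide of 9 is carried as a tight ion pair with the chiral ammonium cation, which should shield one of the two enantiotopic faces of each prenyl-bearing ring carbon so that SN2 attack on the bromomethyl ketone creates the quaternary C5 centre (S) with dearomatisation, C- over O-alkylation being the usual course for such phloroglucinolates with reactive halides in non-polar media; the closest known reaction types are the cinchona-ammonium-catalysed enantioselective alkylative dearomatisation of 3,5-diprenyl acylphloroglucinols by conjugate addition to enals and the non-selective base-mediated dearomative C-alkylation of the same phenols with alkyl halides, an enantioselective SN2 version not having been shown; the cinchonidinium salt or its cinchoninium pseudoenantiomer is to be chosen according to which delivers the (S) centre.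

Step 9
Reactants: 14 (6S)-4-[3,4-bis(triisopropylsilyloxy)benzoyl]-6-[(3R)-3,7-dimethyl-2-oxooct-6-en-1-yl]-3,5-dihydroxy-2,6-bis(3-methylbut-2-en-1-yl)cyclohexa-2,4-dien-1-one
Product: 16 (1S,5S,8S)-3-[3,4-bis(triisopropylsilyloxy)benzoyl]-4-hydroxy-8-methyl-1,5-bis(3-methylbut-2-en-1-yl)-8-(4-methylpent-3-en-1-yl)bicyclo[3.3.1]non-3-ene-2,7,9-trione, via trilithium trienolate 15 (not isolated)
Conditions: LiN(SiMe3)2 (3.0 equiv), THF, −78 → 0 °C; then Fe(acac)3 (2.2 equiv), −78 °C → rt, argon
Reagents that add atoms: lithium bis(trimethylsilyl)amide, [Li]N([Si](C)(C)C)[Si](C)(C)C (lithium in 15 only)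
Why: Proposed new method: trivalent iron should oxidise trienolate 15 at its most electron-rich site, the tetrasubstituted C7–C8 ketone enolate, and the C8 α-keto radical (or its iron-bound equivalent) then adds to C1 of the triketonate, a second electron transfer giving the neutral C2 ketone; the closest known reaction type is the intramolecular oxidative heterocoupling of two different carbonyl enolates by Fe(acac)3 or a divalent copper carboxylate, not yet shown for a bond between two fully substituted carbons or for a triketonate partner. Ring A (C1, C9, C5, C6, C7, C8) closes as a six-membered ring containing both reacting carbons, enol-endo at C8 and with the C1=C2 enolate bond exocyclic to the new ring. C1 is fixed by C5, because the C6–C7–C8 tether can reach C1 only on the ring face that carries it, so the bicycle is necessarily cis-bridged. C8 is set in a chair-like closure in which the longer 4-methylpent-3-enyl chain is expected to point to the open side syn to C9 and methyl into the slot between the C1 prenyl group and O2; this preference is not assured and is the element to be tuned through counter-ion, oxidant and temperature. The step needs C8 over C6 enolisation, secured because a C6 radical could only close a four-membered ring while enolate equilibration at 0 °C feeds the C8 pathway, and C1 over the aroyl-bearing C3, secured by the higher electron density and lower hindrance of the alkyl-substituted carbon, the site at which such triketonates are C-alkylated. The prenyl alkenes should not intercept the electrophilic C8 radical, since the enolate carbon C1 is polarity-matched and held in a six-membered array.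

Step 10
Reactants: 16 (1S,5S,8S)-3-[3,4-bis(triisopropylsilyloxy)benzoyl]-4-hydroxy-8-methyl-1,5-bis(3-methylbut-2-en-1-yl)-8-(4-methylpent-3-en-1-yl)bicyclo[3.3.1]non-3-ene-2,7,9-trione
Product: 18 (1S,5S,8R)-3-[3,4-bis(triisopropylsilyloxy)benzoyl]-4-hydroxy-8-methyl-7-methylidene-1,5-bis(3-methylbut-2-en-1-yl)-8-(4-methylpent-3-en-1-yl)bicyclo[3.3.1]non-3-ene-2,9-dione, via potassium enolate 17 (not isolated)
Conditions: KN(SiMe3)2 (1.0 equiv), THF, 0 °C; then Ph3P=CH2 (from Ph3PCH3Br and KN(SiMe3)2, excess), toluene, 80 °C; NH4Cl (aq.)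
Reagents that add atoms: methyltriphenylphosphonium bromide, C[P+](c1ccccc1)(c1ccccc1)c1ccccc1.[Br-] (as the ylide made in the flask); potassium bis(trimethylsilyl)amide, [K]N([Si](C)(C)C)[Si](C)(C)C (potassium in 17 only)
Why: Wittig methylenation; as the triketonate 17 the C2, C4 and aroyl carbonyls are deactivated and C9 is shielded by two quaternary bridgeheads, so only the C7 ketone should react under the forcing salt-free conditions used for hindered ketones, and no stereocentre is epimerisable.

Step 11
Reactants: 18 (1S,5S,8R)-3-[3,4-bis(triisopropylsilyloxy)benzoyl]-4-hydroxy-8-methyl-7-methylidene-1,5-bis(3-methylbut-2-en-1-yl)-8-(4-methylpent-3-en-1-yl)bicyclo[3.3.1]non-3-ene-2,9-dione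
Product: 19 (1S,5S,8R)-3-[3,4-bis(triisopropylsilyloxy)benzoyl]-8-methyl-7-methylidene-1,5-bis(3-methylbut-2-en-1-yl)-8-(4-methylpent-3-en-1-yl)-4-{[2-(trimethylsilyl)ethoxy]methoxy}bicyclo[3.3.1]non-3-ene-2,9-dione
Conditions: Me3SiCH2CH2OCH2Cl, i-Pr2NEt, CH2Cl2, 0 °C
Reagents that add atoms: 2-(trimethylsilyl)ethoxymethyl chloride, C[Si](C)(C)CCOCCl
Why: O-alkylation of the vinylogous acid (C3 is fully substituted, so only oxygen can react) masks the acidic enol, which would otherwise consume the borane as a stable boron chelate, with a group that leaves under the same fluoride conditions as the aryl silyl ethers.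

Step 12
Reactants: 19 (1S,5S,8R)-3-[3,4-bis(triisopropylsilyloxy)benzoyl]-8-methyl-7-methylidene-1,5-bis(3-methylbut-2-en-1-yl)-8-(4-methylpent-3-en-1-yl)-4-{[2-(trimethylsilyl)ethoxy]methoxy}bicyclo[3.3.1]non-3-ene-2,9-dione; 20 1-bromo-2-methylprop-1-ene
Product: 22 (1S,5S,7S,8R)-3-[3,4-bis(triisopropylsilyloxy)benzoyl]-8-methyl-1,5,7-tris(3-methylbut-2-en-1-yl)-8-(4-methylpent-3-en-1-yl)-4-{[2-(trimethylsilyl)ethoxy]methoxy}bicyclo[3.3.1]non-3-ene-2,9-dione, via B-alkyl-9-BBN 21 (not isolated)
Conditions: 9-BBN, THF, rt; then 20, Pd(dppf)Cl2 (10 mol %), K3PO4 (aq.), DMF, rt → 45 °C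
Reagents that add atoms: 9-borabicyclo[3.3.1]nonane, [H]B1C2CCCC1CCC2 (boron fragment in 21 only)
Why: Hydroboration by 9-BBN should place boron on the terminal carbon of the only 1,1-disubstituted alkene (the prenyl-type trisubstituted alkenes react far more slowly) and deliver hydrogen to C7 from the exo face, the endo face lying in the concave region over the C2–C3–C4 enone bridge and its aroyl group, which sets C7 (S) with the CH2B arm endo; B-alkyl Suzuki–Miyaura coupling with the alkenyl bromide then forms the CH2–CH= bond without touching C7.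

Step 13
Reactants: 22 (1S,5S,7S,8R)-3-[3,4-bis(triisopropylsilyloxy)benzoyl]-8-methyl-1,5,7-tris(3-methylbut-2-en-1-yl)-8-(4-methylpent-3-en-1-yl)-4-{[2-(trimethylsilyl)ethoxy]methoxy}bicyclo[3.3.1]non-3-ene-2,9-dione
Product: 23 (1S,5S,7S,8R)-3-(3,4-dihydroxybenzoyl)-4-hydroxy-8-methyl-1,5,7-tris(3-methylbut-2-en-1-yl)-8-(4-methylpent-3-en-1-yl)bicyclo[3.3.1]non-3-ene-2,9-dione (CNP0108469.1)
Conditions: Bu4NF, AcOH, THF, 0 °C → rt, argon
Reagents that add atoms: none
Why: Fluoride-induced desilylation cleaves both aryl silyl ethers and fragments the silylethoxymethyl enol ether (to Me3SiF, ethene and formaldehyde, the triketonate being a good leaving group); the acetic acid buffer keeps the catechol and the enol/prenyl array out of strongly basic or acidic conditions, and no stereocentre is involved.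

**Compound list**

1 | phloroglucinol | Oc1cc(O)cc(O)c1 | starting material
2 | 1,3,5-tris(methoxymethoxy)benzene | COCOc1cc(OCOC)cc(OCOC)c1 | intermediate
3 | methyl 3,4-dihydroxybenzoate | COC(=O)c1ccc(O)c(O)c1 | starting material
4 | methyl 3,4-bis(triisopropylsilyloxy)benzoate | COC(=O)c1ccc(O[Si](C(C)C)(C(C)C)C(C)C)c(O[Si](C(C)C)(C(C)C)C(C)C)c1 | intermediate
5 | [2,4,6-tris(methoxymethoxy)phenyl]lithium | [Li]c1c(OCOC)cc(OCOC)cc1OCOC | intermediate (not isolated)
6 | [3,4-bis(triisopropylsilyloxy)phenyl][2,4,6-tris(methoxymethoxy)phenyl]methanone | COCOc1cc(OCOC)c(C(=O)c2ccc(O[Si](C(C)C)(C(C)C)C(C)C)c(O[Si](C(C)C)(C(C)C)C(C)C)c2)c(OCOC)c1 | intermediate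
7 | [3,4-bis(triisopropylsilyloxy)phenyl](2,4,6-trihydroxyphenyl)methanone | Oc1cc(O)c(C(=O)c2ccc(O[Si](C(C)C)(C(C)C)C(C)C)c(O[Si](C(C)C)(C(C)C)C(C)C)c2)c(O)c1 | intermediate
8 | prenyl bromide (1-bromo-3-methylbut-2-ene) | CC(C)=CCBr | starting material
9 | [3,4-bis(triisopropylsilyloxy)phenyl][2,4,6-trihydroxy-3,5-bis(3-methylbut-2-en-1-yl)phenyl]methanone | CC(C)=CCc1c(O)c(CC=C(C)C)c(O)c(C(=O)c2ccc(O[Si](C(C)C)(C(C)C)C(C)C)c(O[Si](C(C)C)(C(C)C)C(C)C)c2)c1O | intermediate
10 | (R)-3,7-dimethylocta-1,6-diene (β-citronellene) | CC(C)=CCC[C@@H](C)C=C | starting material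
11 | (R)-3,7-dimethyloct-6-en-2-one | CC(C)=CCC[C@@H](C)C(C)=O | intermediate
12 | trimethyl{[(3R)-3,7-dimethylocta-1,6-dien-2-yl]oxy}silane | CC(C)=CCC[C@@H](C)C(=C)O[Si](C)(C)C | intermediate (not isolated)
13 | (R)-1-bromo-3,7-dimethyloct-6-en-2-one | CC(C)=CCC[C@@H](C)C(=O)CBr | intermediate
14 | C5-alkylated dearomatised aroylphloroglucinol, (5S), side chain (R); key-step precursor | CC(C)=CCC[C@@H](C)C(=O)C[C@]1(CC=C(C)C)C(=O)C(CC=C(C)C)=C(O)C(C(=O)c2ccc(O[Si](C(C)C)(C(C)C)C(C)C)c(O[Si](C(C)C)(C(C)C)C(C)C)c2)=C1O | intermediate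
15 | trilithium trienolate of 14 (C7–C8 ketone enolate and ring dienolate; enolate geometry open) | CC(C)=CCCC(C)=C(O[Li])C[C@]1(CC=C(C)C)C(=O)C(CC=C(C)C)=C(O[Li])C(C(=O)c2ccc(O[Si](C(C)C)(C(C)C)C(C)C)c(O[Si](C(C)C)(C(C)C)C(C)C)c2)=C1O[Li] | intermediate (not isolated)
16 | (1S,5S,8S) bicyclic 2,7,9-trione with C7 ketone; key-step product | CC(C)=CCC[C@]1(C)C(=O)C[C@]2(CC=C(C)C)C(=O)[C@@]1(CC=C(C)C)C(=O)C(C(=O)c3ccc(O[Si](C(C)C)(C(C)C)C(C)C)c(O[Si](C(C)C)(C(C)C)C(C)C)c3)=C2O | intermediate
17 | potassium enolate of 16 | CC(C)=CCC[C@]1(C)C(=O)C[C@]2(CC=C(C)C)C(=O)[C@@]1(CC=C(C)C)C(=O)C(C(=O)c3ccc(O[Si](C(C)C)(C(C)C)C(C)C)c(O[Si](C(C)C)(C(C)C)C(C)C)c3)=C2[O-].[K+] | intermediate (not isolated)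
18 | (1S,5S,8R) C7-methylidene enol | CC(C)=CCC[C@]1(C)C(=C)C[C@]2(CC=C(C)C)C(=O)[C@@]1(CC=C(C)C)C(=O)C(C(=O)c3ccc(O[Si](C(C)C)(C(C)C)C(C)C)c(O[Si](C(C)C)(C(C)C)C(C)C)c3)=C2O | intermediate
19 | (1S,5S,8R) C7-methylidene O4-[2-(trimethylsilyl)ethoxy]methyl enol ether | CC(C)=CCC[C@]1(C)C(=C)C[C@]2(CC=C(C)C)C(=O)[C@@]1(CC=C(C)C)C(=O)C(C(=O)c3ccc(O[Si](C(C)C)(C(C)C)C(C)C)c(O[Si](C(C)C)(C(C)C)C(C)C)c3)=C2OCOCC[Si](C)(C)C | intermediate
20 | 1-bromo-2-methylprop-1-ene | CC(C)=CBr | starting material
21 | (1S,5S,7S,8R) 7-endo-[(9-borabicyclo[3.3.1]nonan-9-yl)methyl] compound | CC(C)=CCC[C@]1(C)[C@@H](CB4C5CCCC4CCC5)C[C@]2(CC=C(C)C)C(=O)[C@@]1(CC=C(C)C)C(=O)C(C(=O)c3ccc(O[Si](C(C)C)(C(C)C)C(C)C)c(O[Si](C(C)C)(C(C)C)C(C)C)c3)=C2OCOCC[Si](C)(C)C | intermediate (not isolated)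
22 | (1S,5S,7S,8R) fully protected target (7-endo prenyl) | CC(C)=CCC[C@]1(C)[C@@H](CC=C(C)C)C[C@]2(CC=C(C)C)C(=O)[C@@]1(CC=C(C)C)C(=O)C(C(=O)c3ccc(O[Si](C(C)C)(C(C)C)C(C)C)c(O[Si](C(C)C)(C(C)C)C(C)C)c3)=C2OCOCC[Si](C)(C)C | intermediate
23 | CNP0108469.1, (1S,5S,7S,8R)-3-(3,4-dihydroxybenzoyl)-4-hydroxy-8-methyl-1,5,7-tris(3-methylbut-2-en-1-yl)-8-(4-methylpent-3-en-1-yl)bicyclo[3.3.1]non-3-ene-2,9-dione | CC(C)=CCC[C@]1(C)[C@@H](CC=C(C)C)C[C@]2(CC=C(C)C)C(=O)[C@@]1(CC=C(C)C)C(=O)C(C(=O)c1ccc(O)c(O)c1)=C2O | target

**Step count and risks**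

Total steps: 13. Longest linear sequence: 10 steps (1 → 2 → 6 → 7 → 9 → 14 → 16 → 18 → 19 → 22 → 23; steps 1, 3, 4, 5, 8, 9, 10, 11, 12, 13).

Steps most likely to fail:

1. Step 9. The oxidation may be diverted before the C–C bond forms: oxidation of the unproductive C6 enolate, capture of the C8 radical by a prenyl alkene or by a triketonate oxygen, or transfer of an acetylacetonate ligand. The closure may also favour the C8 epimer or the acyl-bearing C3. The fallback uses known chemistry and sets out from 14. Exhaustive silylation with Me3SiOTf/Et3N (CH2Cl2, 0 °C → rt, thermodynamic control) should give the tris(trimethylsilyl) derivative F1, in which the side-chain ketone is fixed as the more substituted C7–C8 silyl enol ether and the ring as a bis(silyloxy) dienone. Oxidative coupling of the two enol silyl ether units with (NH4)2Ce(NO3)6/NaHCO3 in MeCN at −30 °C follows; this is the established tetravalent-cerium coupling of silyl enol ethers through the radical cation of the more electron-rich partner, also known intramolecularly. Aqueous work-up removes the remaining silyl group and the route is rejoined at 16. The site of enolisation is then fixed before the oxidant is added.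

2. Step 8. The ion pair may discriminate poorly between the two enantiotopic faces of the reacting ring carbon, and O-alkylation or hydroxide attack on the bromoketone may compete. The fallback sets out from 9 and 13. Alkylation under the achiral conditions of step 5 (DBU, THF, 0 °C), the established non-selective dearomative C-alkylation of such phenols by alkyl halides, should give the C5-epimeric mixture F2. Because the side chain of 13 is one enantiomer, its two components are diastereomers. Preparative HPLC on a cellulose tris(3,5-dimethylphenylcarbamate) phase would separate 14 from its (5R) epimer F3, and the route is rejoined at 14.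

3. Step 12. Transmetalation of the β-branched alkylborane held near the concave face may be slow, letting protodeboronation compete, and hydrogen delivery to C7 may not be fully exo-selective. The fallback sets out from 19. Hydroboration as before to 21, then oxidation with NaBO3·4H2O (THF/H2O) in place of the coupling, should give the endo primary alcohol F4; a C7 epimer, if present, would be removed here by chromatography. Appel iodination (I2, PPh3, imidazole) gives the primary iodide F5. Nickel-catalysed reductive cross-electrophile coupling of F5 with 20 (NiI2, 4,4′-di-tert-butyl-2,2′-bipyridine, Mn powder, NaI, DMA, rt), an established alkyl halide–alkenyl bromide coupling tolerant of ketones, rejoins the route at 22.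

**Further compounds**

F1 | step 9 | tris(trimethylsilyl) derivative of 14 (C7–C8 silyl enol ether, O2,O4-bis-silylated ring) | CC(C)=CCCC(C)=C(O[Si](C)(C)C)C[C@]1(CC=C(C)C)C(=O)C(CC=C(C)C)=C(O[Si](C)(C)C)C(C(=O)c2ccc(O[Si](C(C)C)(C(C)C)C(C)C)c(O[Si](C(C)C)(C(C)C)C(C)C)c2)=C1O[Si](C)(C)C
F2 | step 8 | C5-epimeric mixture (14 plus F3) | CC(C)=CCC[C@@H](C)C(=O)CC1(CC=C(C)C)C(=O)C(CC=C(C)C)=C(O)C(C(=O)c2ccc(O[Si](C(C)C)(C(C)C)C(C)C)c(O[Si](C(C)C)(C(C)C)C(C)C)c2)=C1O
F3 | step 8 | (5R) epimer of 14 | CC(C)=CCC[C@@H](C)C(=O)C[C@@]1(CC=C(C)C)C(=O)C(CC=C(C)C)=C(O)C(C(=O)c2ccc(O[Si](C(C)C)(C(C)C)C(C)C)c(O[Si](C(C)C)(C(C)C)C(C)C)c2)=C1O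
F4 | step 12 | 7-endo-hydroxymethyl analogue of 22 (primary alcohol) | CC(C)=CCC[C@]1(C)[C@@H](CO)C[C@]2(CC=C(C)C)C(=O)[C@@]1(CC=C(C)C)C(=O)C(C(=O)c3ccc(O[Si](C(C)C)(C(C)C)C(C)C)c(O[Si](C(C)C)(C(C)C)C(C)C)c3)=C2OCOCC[Si](C)(C)C
F5 | step 12 | 7-endo-iodomethyl analogue of 22 (primary iodide) | CC(C)=CCC[C@]1(C)[C@@H](CI)C[C@]2(CC=C(C)C)C(=O)[C@@]1(CC=C(C)C)C(=O)C(C(=O)c3ccc(O[Si](C(C)C)(C(C)C)C(C)C)c(O[Si](C(C)C)(C(C)C)C(C)C)c3)=C2OCOCC[Si](C)(C)C
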